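Ring B is cut back by two carbons. The fragment C5–C6–C1–C2 with the C2 ketone is treated as a 3,3-disubstituted cyclobutanone whose two acyl–CH2 bonds (C2–C1 and C2–C5) are enantiotopic. A chiral zerovalent nickel catalyst inserts a silylated propargyl ether into one of them. This single operation forms C2–C3 and C4–C5, closes ring B as a cyclohexenone, puts C15 on C3 and fixes the spiro carbon C6. The precursor is an achiral cyclobutanone that bears on C6 the isopropenyl group (C7, C8, C14) and the chain CMe2CH2CH2OAc (C11, C10, C9). Ring B is completed first. Ring A is closed last by a carbonyl-ene reaction.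

Key step: step 10

Locants: chamigrene numbering is used for all intermediates. C6 is the spiro carbon. C1–C5 complete ring B (C2 carbonyl, C3 carbinol carbon carrying C15). C7–C11 complete ring A (C14 on C7, hydroxyl on C9, bromine on C10, two methyls on C11).

Assumption: the sense of induction of the chiral ligand cannot be derived from a model; both antipodes are available, and the one that gives (S)-22 is used.

Design choices:
- Silicon on the alkyne is BnMe2Si, because a trialkylsilyl group on the β-carbon of an enone resists acid, whereas BnMe2Si leaves with fluoride.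
- O9 is an acetate, which is stable to fluoride and is lost in step 14 without a separate step.
- O15 is a 4-methoxybenzyl (PMB) ether, removed oxidatively in the presence of alkenes.
- The ketone is masked as a dimethyl ketal, which cleaves under acid too mild to protonate the isopropenylcyclobutane.
- All basic steps come before the bromohydrin is made.

Step 1
Reactants: 1 3,3-dimethoxycyclobutane-1-carboxylic acid; 2 3-methylbut-2-en-1-ol (prenol)
Product: 3 3-methylbut-2-en-1-yl 3,3-dimethoxycyclobutane-1-carboxylate
Conditions: DCC, DMAP (cat.), CH2Cl2, 0 °C to rt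
Reagents that add atoms: none
Why: Steglich esterification (carbodiimide activation with DMAP as acyl-transfer catalyst) joins acid and allylic alcohol under neutral conditions that leave the dimethyl ketal and the acid-sensitive prenyl group intact.

Step 2
Reactants: 3 3-methylbut-2-en-1-yl 3,3-dimethoxycyclobutane-1-carboxylate
Product: 7 3,3-dimethoxy-1-(2-methylbut-3-en-2-yl)cyclobutane-1-carboxylic acid, via lithium ester enolate 4 (not isolated), via silyl ketene acetal 5 (not isolated), via trimethylsilyl ester 6 (not isolated)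
Conditions: LiN(iPr)2, THF, −78 °C; Me3SiCl, −78 °C to rt, then 60 °C; H2O, aq. citric acid to pH 4
Reagents that add atoms: chlorotrimethylsilane, C[Si](C)(C)Cl (silicon only in 5 and 6); lithium diisopropylamide, [Li]N(C(C)C)C(C)C (lithium only in 4)
Why: Ireland–Claisen rearrangement, in which silyl ketene acetal 5 undergoes a [3,3]-sigmatropic shift that joins C6 to C11 intramolecularly and so sets two adjacent quaternary carbons, while no stereocentre arises because the cyclobutane keeps its mirror plane.

Step 3
Reactants: 7 3,3-dimethoxy-1-(2-methylbut-3-en-2-yl)cyclobutane-1-carboxylic acid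
Product: 9 1-[3,3-dimethoxy-1-(2-methylbut-3-en-2-yl)cyclobutyl]ethan-1-one, via dilithium gem-diolate 8 (not isolated)
Conditions: MeLi (2.5 equiv), Et2O, 0 °C to rt; inverse quench into ice-water
Reagents that add atoms: methyllithium, [Li]C
Why: Addition of methyllithium to a lithium carboxylate stops at gem-diolate 8, which cannot collapse before the aqueous quench, so the hindered acid should give the methyl ketone at C7 and not the tertiary alcohol.

Step 4
Reactants: 9 1-[3,3-dimethoxy-1-(2-methylbut-3-en-2-yl)cyclobutyl]ethan-1-one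
Product: 10 1,1-dimethoxy-3-(2-methylbut-3-en-2-yl)-3-(prop-1-en-2-yl)cyclobutane
Conditions: Cp2TiMe2 (3 equiv), toluene, 75 °C, dark
Reagents that add atoms: dimethyltitanocene Cp2TiMe2, C[Ti](C)(C1C=CC=C1)C1C=CC=C1
Why: Petasis methylenation, in which the small, non-basic titanium methylidene formed on heating converts hindered, enolisable ketones into 1,1-disubstituted alkenes where a phosphorus ylide would mainly enolise, and ketal and vinyl group are left alone.

Step 5
Reactants: 10 1,1-dimethoxy-3-(2-methylbut-3-en-2-yl)-3-(prop-1-en-2-yl)cyclobutane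
Product: 12 3-[3,3-dimethoxy-1-(prop-1-en-2-yl)cyclobutyl]-3-methylbutan-1-ol, via trialkylborane 11 (not isolated)
Conditions: Sia2BH [BH3·THF + 2-methylbut-2-ene, THF, 0 °C], 0 °C to rt; then NaOH, H2O2, 0 °C
Reagents that add atoms: hydrogen peroxide, OO (oxygen on C9); disiamylborane, CC(C)C(C)BC(C)C(C)C (boron only in 11)
Why: Hydroboration–oxidation with a bulky dialkylborane, which prefers monosubstituted over 1,1-disubstituted alkenes, should pick the vinyl group over the isopropenyl group shielded by quaternary C6 and should place boron on terminal C9.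

Step 6
Reactants: 12 3-[3,3-dimethoxy-1-(prop-1-en-2-yl)cyclobutyl]-3-methylbutan-1-ol
Product: 13 3-[3,3-dimethoxy-1-(prop-1-en-2-yl)cyclobutyl]-3-methylbutyl acetate
Conditions: Ac2O, pyridine, DMAP (cat.), CH2Cl2, rt
Reagents that add atoms: acetic anhydride, CC(=O)OC(C)=O
Why: DMAP-catalysed acylation of a primary alcohol gives an ester that survives the mild acid of step 7, the nickel catalyst, brief fluoride treatment and the low-temperature hydride of step 12.

Step 7
Reactants: 13 3-[3,3-dimethoxy-1-(prop-1-en-2-yl)cyclobutyl]-3-methylbutyl acetate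
Product: 14 3-methyl-3-[3-oxo-1-(prop-1-en-2-yl)cyclobutyl]butyl acetate (achiral)
Conditions: p-TsOH·H2O (5 mol %), acetone–H2O, rt
Reagents that add atoms: water, O
Why: Acid-catalysed hydrolysis of an open-chain dimethyl ketal proceeds far faster than protonation of the isopropenyl group, which has to be avoided because the resulting cyclobutylcarbinyl cation would ring-expand.

Step 8
Reactants: 15 prop-2-yn-1-ol
Product: 17 1-methoxy-4-[(prop-2-yn-1-yloxy)methyl]benzene, via sodium alkoxide 16 (not isolated)
Conditions: NaH, THF–DMF, 0 °C; PMBCl, Bu4NI (cat.), 0 °C to rt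
Reagents that add atoms: 4-methoxybenzyl chloride, COc1ccc(CCl)cc1; sodium hydride, [Na+].[H-] (sodium only in 16)
Why: Williamson ether synthesis on the alkoxide of a primary alcohol with a reactive benzylic chloride installs the oxidatively removable group on O15.

Step 9
Reactants: 17 1-methoxy-4-[(prop-2-yn-1-yloxy)methyl]benzene
Product: 19 benzyl{3-[(4-methoxybenzyl)oxy]prop-1-yn-1-yl}dimethylsilane, via lithium acetylide 18 (not isolated)
Conditions: n-BuLi, THF, −78 °C; BnMe2SiCl, −78 °C to rt
Reagents that add atoms: benzylchlorodimethylsilane, C[Si](C)(Cl)Cc1ccccc1; n-butyllithium, [Li]CCCC (lithium only in 18)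
Why: Deprotonation of the terminal alkyne and C-silylation of the acetylide give an internal alkyne whose two ends differ strongly in size, as the regiochemistry of step 10 requires.

Step 10
Reactants: 14 3-methyl-3-[3-oxo-1-(prop-1-en-2-yl)cyclobutyl]butyl acetate; 19 benzyl{3-[(4-methoxybenzyl)oxy]prop-1-yn-1-yl}dimethylsilane
Product: 22 (S)-3-[3-(benzyldimethylsilyl)-4-(4-methoxybenzyloxymethyl)-5-oxo-1-(prop-1-en-2-yl)cyclohex-3-en-1-yl]-3-methylbutyl acetate, via oxanickelacyclopentene 20 (not isolated), via nickelacycloheptenone 21 (not isolated)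
Conditions: Ni(cod)2 (10 mol %), (1,1'-binaphthyl-2,2'-diyl) N,N-bis(1-phenylethyl)phosphoramidite (20 mol %; diastereomer with the axis unlike both benzylic centres, enantiomer as required for (S)-22), toluene, 90 °C, 19 (1.5 equiv) added slowly
Reagents that add atoms: none
Why: Proposed new method: zerovalent nickel bound to the chiral phosphoramidite should couple the strained C2 carbonyl of 14 with alkyne 19 by oxidative cyclisation to oxanickelacyclopentene 20, in which C3 is bonded to C2 and the silyl-bearing C4 to nickel, and β-carbon elimination then cleaves one C2–CH2 bond with release of ring strain to give nickelacycloheptenone 21. Ring B closes by C(sp2)–C(sp3) reductive elimination from 21, which forms C4–C5 and returns zerovalent nickel, so that the four-membered ring grows by two carbons in a formal [4+2] process. The closest known reaction type is the Ni(cod)2–trialkylphosphine-catalysed intermolecular insertion of internal alkynes into 3,3-disubstituted cyclobutanones, and ligand-controlled choice between enantiotopic cyclobutanone bonds is known only for intramolecular alkene insertion, so the new element is the union of an unsymmetrical intermolecular alkyne with enantiotopic bond selection. C6, the only new stereocentre, is fixed in the β-carbon elimination, where the chiral ligand decides whether C2–C5 or C2–C1 breaks, helped by the large difference in shape between the flat isopropenyl group and the tert-alkyl chain on C6. The regioselectivity that is needed is secured by the bulky BnMe2Si group, which avoids the congested new C2–C3 bond and sits next to nickel. Chemoselectivity for the alkyne rests on the hindered 1,1-disubstituted alkene on C6, which cannot reach the carbonyl group, and on the inertness of the alkyl acetate and the benzylic ether towards the catalyst.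

Step 11
Reactants: 22 (S)-3-[3-(benzyldimethylsilyl)-4-(4-methoxybenzyloxymethyl)-5-oxo-1-(prop-1-en-2-yl)cyclohex-3-en-1-yl]-3-methylbutyl acetate
Product: 23 (R)-3-[4-(4-methoxybenzyloxymethyl)-5-oxo-1-(prop-1-en-2-yl)cyclohex-3-en-1-yl]-3-methylbutyl acetate
Conditions: Bu4NF (2.5 equiv), wet THF, 0 °C, short contact time
Reagents that add atoms: none
Why: Fluoride-promoted protodesilylation of a benzyldimethylsilyl alkene, in which fluoride first expels the benzyl group and the resulting fluorosilane becomes hypervalent so that the C4–Si bond is protonated, a cleavage that the electron-poor C4 favours, while C6 is untouched and its descriptor changes only because silicon leaves.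

Step 12
Reactants: 23 (R)-3-[4-(4-methoxybenzyloxymethyl)-5-oxo-1-(prop-1-en-2-yl)cyclohex-3-en-1-yl]-3-methylbutyl acetate
Product: 25 3-[(1R,4R)-4-hydroxy-4-(4-methoxybenzyloxymethyl)-3-oxo-1-(prop-1-en-2-yl)cyclohexyl]-3-methylbutyl acetate, via lithium enolate 24 (not isolated)
Conditions: LiBH(s-Bu)3 (1.05 equiv), THF, −78 °C; 2-(phenylsulfonyl)-3-phenyloxaziridine, −78 °C; AcOH quench
Reagents that add atoms: 2-(phenylsulfonyl)-3-phenyloxaziridine, O=S(=O)(c1ccccc1)N1OC1c1ccccc1 (oxygen on C3); lithium tri-sec-butylborohydride, [Li+].CCC(C)[BH-](C(C)CC)C(C)CC (lithium only in 24)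
Why: Conjugate reduction of a β-unsubstituted cyclohexenone by the bulky borohydride gives regiodefined enolate 24, whose N-sulfonyloxaziridine hydroxylation occurs at C3 by axial attack on the face opposite to the axial isopropenyl group (the tert-alkyl chain on C6 stays equatorial), which puts the hydroxyl cis to C11 as the target requires, while −78 °C suppresses E1cB loss of the C15 alkoxide.

Step 13
Reactants: 25 3-[(1R,4R)-4-hydroxy-4-(4-methoxybenzyloxymethyl)-3-oxo-1-(prop-1-en-2-yl)cyclohexyl]-3-methylbutyl acetate
Product: 26 3-[(1R,4R)-4-hydroxy-4-(hydroxymethyl)-3-oxo-1-(prop-1-en-2-yl)cyclohexyl]-3-methylbutyl acetate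
Conditions: DDQ, CH2Cl2–pH 7 buffer, 0 °C
Reagents that add atoms: none
Why: Oxidative cleavage of the electron-rich 4-methoxybenzyl ether by DDQ in wet solvent (hydride abstraction, then hydrolysis of the oxocarbenium ion) frees O15 without touching alkene, acetate or ketol, which hydrogenolysis of a plain benzyl ether could not achieve.

Step 14
Reactants: 26 3-[(1R,4R)-4-hydroxy-4-(hydroxymethyl)-3-oxo-1-(prop-1-en-2-yl)cyclohexyl]-3-methylbutyl acetate
Product: 28 (3R,6R)-6-(4-hydroxy-2-methylbutan-2-yl)-6-(prop-1-en-2-yl)-1-oxaspiro[2.5]octan-4-one, via primary mesylate 27 (not isolated)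
Conditions: MsCl, Et3N, CH2Cl2, −20 °C; then K2CO3, MeOH, 0 °C to rt
Reagents that add atoms: methanesulfonyl chloride, CS(=O)(=O)Cl (only in 27)
Why: Chemoselective mesylation of the primary hydroxyl followed by intramolecular Williamson closure (3-exo-tet SN2 at C15, so the C3–O bond and its configuration are untouched) gives the spiro-epoxide, and the same methanolic carbonate transesterifies the acetate so that O9 is freed without a separate step.

Step 15
Reactants: 28 (3R,6R)-6-(4-hydroxy-2-methylbutan-2-yl)-6-(prop-1-en-2-yl)-1-oxaspiro[2.5]octan-4-one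
Product: 29 (2S,5R)-2-(chloromethyl)-2-hydroxy-5-(4-hydroxy-2-methylbutan-2-yl)-5-(prop-1-en-2-yl)cyclohexan-1-one
Conditions: LiCl, AcOH, THF, rt
Reagents that add atoms: lithium chloride, [Li+].[Cl-]
Why: Buffered halide opening of a terminal epoxide, in which chloride attacks the unhindered C15 by SN2 because C3 is quaternary and a cation there would be destabilised by the adjacent carbonyl, so C3 keeps its geometry and becomes S only because CH2Cl outranks the carbonyl carbon.

Step 16
Reactants: 29 (2S,5R)-2-(chloromethyl)-2-hydroxy-5-(4-hydroxy-2-methylbutan-2-yl)-5-(prop-1-en-2-yl)cyclohexan-1-one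
Product: 30 3-[(1R,4S)-4-(chloromethyl)-4-hydroxy-3-oxo-1-(prop-1-en-2-yl)cyclohexyl]-3-methylbutanal
Conditions: Dess–Martin periodinane, CH2Cl2, 0 °C to rt
Reagents that add atoms: none
Why: Dess–Martin oxidation converts the only oxidisable alcohol, the primary C9 hydroxyl, into the aldehyde under near-neutral conditions that neither close the chlorohydrin nor disturb the tertiary ketol.

Step 17
Reactants: 30 3-[(1R,4S)-4-(chloromethyl)-4-hydroxy-3-oxo-1-(prop-1-en-2-yl)cyclohexyl]-3-methylbutanal
Product: 31 (2R)-2-bromo-3-[(1R,4S)-4-(chloromethyl)-4-hydroxy-3-oxo-1-(prop-1-en-2-yl)cyclohexyl]-3-methylbutanal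
Conditions: (R)-2-{bis[3,5-bis(trifluoromethyl)phenyl](trimethylsilyloxy)methyl}pyrrolidine (20 mol %), PhCO2H (20 mol %), 4,4-dibromo-2,6-di-tert-butylcyclohexa-2,5-dien-1-one, CH2Cl2–pentane, −24 °C; short silica plug, used at once
Reagents that add atoms: 4,4-dibromo-2,6-di-tert-butylcyclohexa-2,5-dien-1-one, O=C1C(C(C)(C)C)=CC(Br)(Br)C=C1C(C)(C)C
Why: Enamine-catalysed asymmetric α-bromination of an aldehyde, known also for β-quaternary aldehydes, in which the diaryl(silyloxy)methyl group of the R catalyst shields one face of the E-enamine so that bromine is delivered to give 10R under catalyst control, while the hindered C2 ketone forms no enamine and the mild bromine donor spares the isopropenyl group.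

Step 18
Reactants: 31 (2R)-2-bromo-3-[(1R,4S)-4-(chloromethyl)-4-hydroxy-3-oxo-1-(prop-1-en-2-yl)cyclohexyl]-3-methylbutanal
Product: 32 (3S,6R,9S,10R)-10-bromo-3-(chloromethyl)-3,9-dihydroxy-11,11-dimethyl-7-methylidenespiro[5.5]undecan-2-one
Conditions: Me2AlCl (3 equiv), CH2Cl2, −78 to −20 °C; H2O quench
Reagents that add atoms: none
Why: Lewis acid-promoted intramolecular carbonyl-ene reaction with the tether on the central alkene carbon, in which C8 attacks C9 while a hydrogen of the C14 methyl passes to oxygen through a chair with the aldehyde oxygen axial (it must reach C14–H) and C10–Br equatorial and anti to the incoming C8 (Felkin–Anh), which closes ring A, creates the exocyclic methylene and sets 9S as the cis-bromohydrin, the first equivalent of Me2AlCl being consumed by the C3 hydroxyl.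

Compound list
1 | 3,3-dimethoxycyclobutane-1-carboxylic acid | COC1(OC)CC(C1)C(=O)O | starting material
2 | 3-methylbut-2-en-1-ol (prenol) | CC(C)=CCO | starting material
3 | 3-methylbut-2-en-1-yl 3,3-dimethoxycyclobutane-1-carboxylate | COC1(OC)CC(C1)C(=O)OCC=C(C)C | intermediate
4 | lithium enolate of ester 3 | COC1(OC)CC(C1)=C(O[Li])OCC=C(C)C | intermediate
5 | trimethylsilyl ketene acetal of ester 3 | COC1(OC)CC(C1)=C(O[Si](C)(C)C)OCC=C(C)C | intermediate
6 | trimethylsilyl 3,3-dimethoxy-1-(2-methylbut-3-en-2-yl)cyclobutane-1-carboxylate | COC1(OC)CC(C1)(C(C)(C)C=C)C(=O)O[Si](C)(C)C | intermediate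
7 | 3,3-dimethoxy-1-(2-methylbut-3-en-2-yl)cyclobutane-1-carboxylic acid (achiral) | COC1(OC)CC(C1)(C(C)(C)C=C)C(=O)O | intermediate
8 | dilithium 1-[3,3-dimethoxy-1-(2-methylbut-3-en-2-yl)cyclobutyl]ethane-1,1-diolate | COC1(OC)CC(C1)(C(C)(C)C=C)C(C)(O[Li])O[Li] | intermediate
9 | 1-[3,3-dimethoxy-1-(2-methylbut-3-en-2-yl)cyclobutyl]ethan-1-one | COC1(OC)CC(C1)(C(C)(C)C=C)C(C)=O | intermediate
10 | 1,1-dimethoxy-3-(2-methylbut-3-en-2-yl)-3-(prop-1-en-2-yl)cyclobutane | COC1(OC)CC(C1)(C(C)(C)C=C)C(C)=C | intermediate
11 | {3-[3,3-dimethoxy-1-(prop-1-en-2-yl)cyclobutyl]-3-methylbutyl}bis(3-methylbutan-2-yl)borane | COC1(OC)CC(C1)(C(C)=C)C(C)(C)CCB(C(C)C(C)C)C(C)C(C)C | intermediate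
12 | 3-[3,3-dimethoxy-1-(prop-1-en-2-yl)cyclobutyl]-3-methylbutan-1-ol | COC1(OC)CC(C1)(C(C)=C)C(C)(C)CCO | intermediate
13 | 3-[3,3-dimethoxy-1-(prop-1-en-2-yl)cyclobutyl]-3-methylbutyl acetate | COC1(OC)CC(C1)(C(C)=C)C(C)(C)CCOC(C)=O | intermediate
14 | 3-methyl-3-[3-oxo-1-(prop-1-en-2-yl)cyclobutyl]butyl acetate (achiral precursor of the key step) | O=C1CC(C(C)=C)(C(C)(C)CCOC(C)=O)C1 | intermediate
15 | prop-2-yn-1-ol | C#CCO | starting material
16 | sodium prop-2-yn-1-olate | [Na+].[O-]CC#C | intermediate
17 | 1-methoxy-4-[(prop-2-yn-1-yloxy)methyl]benzene | C#CCOCc1ccc(OC)cc1 | intermediate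
18 | lithium acetylide of 17 | [Li]C#CCOCc1ccc(OC)cc1 | intermediate
19 | benzyl{3-[(4-methoxybenzyl)oxy]prop-1-yn-1-yl}dimethylsilane | C[Si](C)(Cc1ccccc1)C#CCOCc1ccc(OC)cc1 | intermediate
20 | spiro oxanickelacyclopentene, O and C4 on nickel, C3 bonded to C2 (ligand not drawn, configuration at C2 not specified) | O1[Ni]C([Si](C)(C)Cc2ccccc2)=C(COCc2ccc(OC)cc2)C13CC(C(C)=C)(C(C)(C)CCOC(C)=O)C3 | intermediate
21 | seven-membered nickelacycloheptenone, C4 and C5 on nickel, C6 configured as in 22 (ligand not drawn) | O=C1C[C@](C(C)=C)(C(C)(C)CCOC(C)=O)C[Ni]C([Si](C)(C)Cc2ccccc2)=C1COCc1ccc(OC)cc1 | intermediate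
22 | (S)-3-[3-(benzyldimethylsilyl)-4-(4-methoxybenzyloxymethyl)-5-oxo-1-(prop-1-en-2-yl)cyclohex-3-en-1-yl]-3-methylbutyl acetate (ring B enone, product of the key step) | O=C1C[C@](C(C)=C)(C(C)(C)CCOC(C)=O)CC([Si](C)(C)Cc2ccccc2)=C1COCc1ccc(OC)cc1 | intermediate
23 | (R)-3-[4-(4-methoxybenzyloxymethyl)-5-oxo-1-(prop-1-en-2-yl)cyclohex-3-en-1-yl]-3-methylbutyl acetate | O=C1C[C@](C(C)=C)(C(C)(C)CCOC(C)=O)CC=C1COCc1ccc(OC)cc1 | intermediate
24 | lithium C2–C3 enolate from 23 (6R) | [Li]OC1=C(COCc2ccc(OC)cc2)CC[C@@](C(C)=C)(C(C)(C)CCOC(C)=O)C1 | intermediate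
25 | 3-[(1R,4R)-4-hydroxy-4-(4-methoxybenzyloxymethyl)-3-oxo-1-(prop-1-en-2-yl)cyclohexyl]-3-methylbutyl acetate (C3–OH cis to C11) | O=C1C[C@](C(C)=C)(C(C)(C)CCOC(C)=O)CC[C@@]1(O)COCc1ccc(OC)cc1 | intermediate
26 | 3-[(1R,4R)-4-hydroxy-4-(hydroxymethyl)-3-oxo-1-(prop-1-en-2-yl)cyclohexyl]-3-methylbutyl acetate | O=C1C[C@](C(C)=C)(C(C)(C)CCOC(C)=O)CC[C@@]1(O)CO | intermediate
27 | 3-[(1R,4R)-4-hydroxy-4-(methylsulfonyloxymethyl)-3-oxo-1-(prop-1-en-2-yl)cyclohexyl]-3-methylbutyl acetate | O=C1C[C@](C(C)=C)(C(C)(C)CCOC(C)=O)CC[C@@]1(O)COS(C)(=O)=O | intermediate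
28 | (3R,6R)-6-(4-hydroxy-2-methylbutan-2-yl)-6-(prop-1-en-2-yl)-1-oxaspiro[2.5]octan-4-one | O=C1C[C@](C(C)=C)(C(C)(C)CCO)CC[C@@]12CO2 | intermediate
29 | (2S,5R)-2-(chloromethyl)-2-hydroxy-5-(4-hydroxy-2-methylbutan-2-yl)-5-(prop-1-en-2-yl)cyclohexan-1-one | O=C1C[C@](C(C)=C)(C(C)(C)CCO)CC[C@@]1(O)CCl | intermediate
30 | 3-[(1R,4S)-4-(chloromethyl)-4-hydroxy-3-oxo-1-(prop-1-en-2-yl)cyclohexyl]-3-methylbutanal | O=C1C[C@](C(C)=C)(C(C)(C)CC=O)CC[C@@]1(O)CCl | intermediate
31 | (2R)-2-bromo-3-[(1R,4S)-4-(chloromethyl)-4-hydroxy-3-oxo-1-(prop-1-en-2-yl)cyclohexyl]-3-methylbutanal | O=C1C[C@](C(C)=C)(C(C)(C)[C@@H](Br)C=O)CC[C@@]1(O)CCl | intermediate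
32 | (3S,6R,9S,10R)-10-bromo-3-(chloromethyl)-3,9-dihydroxy-11,11-dimethyl-7-methylidenespiro[5.5]undecan-2-one | C=C1C[C@H](O)[C@H](Br)C(C)(C)[C@@]12CC[C@@](O)(CCl)C(=O)C2 | target

Total step count: 18. Longest linear sequence: 16 (steps 1–7 and 10–18; steps 8 and 9 form the alkyne branch).

Steps most likely to fail

Step 10. Alkyne oligomerisation may outrun oxidative cyclisation at the hindered ketone, or the ligand may fail to distinguish the two C2–CH2 bonds. The fallback uses known chemistry, sets out from 14 and comes back at 23, and makes the three bonds one at a time.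
- 2,3-Dibromopropene and 4-methoxybenzyl alcohol (NaH, THF) give 2-bromoallyl 4-methoxybenzyl ether F1.
- Its alkenylcerium reagent (t-BuLi, then CeCl3, THF, −78 °C) adds to the ketone of 14 in preference to the acetate and forms C2–C3 in the tertiary alkenylcyclobutanol F2.
- Palladium-catalysed enantioselective ring-opening vinylation of tertiary cyclobutanols follows (Pd(OAc)2, chiral ferrocenyl P,N ligand, Cs2CO3, vinyl bromide, toluene, 60 °C). A divalent palladium alkoxide undergoes β-carbon elimination, and the neopentyl alkylpalladium, which has no β-hydrogen, couples with the vinyl group. This forms C4–C5 and sets C6 in the acyclic dienone F3.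
- Ring-closing metathesis with the second-generation Hoveyda–Grubbs catalyst (CH2Cl2, 40 °C) starts at the monosubstituted alkene, joins C4 to C3 and gives 23. The hindered isopropenyl group stays out of the metathesis.

Step 18. Facial selectivity at the aldehyde carbon C9 may be poor, or the Lewis acid may be diverted by the free ketol. The fallback sets out from 31 and comes back at 32, and C9 is set by hydride delivery rather than by the ring closure.
- Whatever mixture of 32 and its trans-bromohydrin C9 epimer F6 the closure delivers is oxidised at the secondary carbinol with Dess–Martin periodinane (CH2Cl2, 0 °C; the tertiary C3 hydroxyl is inert) to the 10-bromo-2,9-diketone F7.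
- i-Bu2AlH (CH2Cl2, −78 °C, one extra equivalent for the C3 hydroxyl) should reduce the more electrophilic and less shielded α-bromo ketone.
- Hydride should approach from the equatorial side, because the axial methyl group on C11 blocks axial approach. The hydroxyl then ends axial and cis to bromine, as in 32.

Step 12. The C15 alkoxide may be lost from enolate 24 by E1cB elimination, or the oxidant may attack the wrong face. The fallback sets out from 23 and comes back at 25, and replaces the metal enolate by a neutral enol ether.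
- RhCl(PPh3)3-catalysed 1,4-hydrosilylation with Et3SiH (toluene, 50 °C) gives the triethylsilyl enol ether F4, which cannot eliminate.
- Rubottom oxidation with dimethyldioxirane (acetone–CH2Cl2, −78 °C) is selective for the electron-rich tetrasubstituted enol ether over the isopropenyl group. It is directed to the face opposite to the axial isopropenyl group and gives, after silyl migration, the α-triethylsilyloxy ketone F5.
- HF·pyridine (THF, 0 °C) frees 25.

Further compounds
F1 | step 10 | 2-bromoallyl 4-methoxybenzyl ether | C=C(Br)COCc1ccc(OC)cc1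
F2 | step 10 | 3-{3-hydroxy-3-[3-(4-methoxybenzyloxy)prop-1-en-2-yl]-1-(prop-1-en-2-yl)cyclobutyl}-3-methylbutyl acetate (achiral, cis or trans) | OC1(C(=C)COCc2ccc(OC)cc2)CC(C(C)=C)(C(C)(C)CCOC(C)=O)C1
F3 | step 10 | (R)-3-allyl-3-isopropenyl dienone: C2 ketone bearing C3(=CH2)CH2OPMB, C5 bearing the vinyl carbon C4, C6 bearing isopropenyl and CMe2CH2CH2OAc | C=CC[C@@](C(C)=C)(C(C)(C)CCOC(C)=O)CC(=O)C(=C)COCc1ccc(OC)cc1
F4 | step 12 | triethylsilyl C2–C3 enol ether from 23 (6R) | CC[Si](CC)(CC)OC1=C(COCc2ccc(OC)cc2)CC[C@@](C(C)=C)(C(C)(C)CCOC(C)=O)C1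
F5 | step 12 | O3-triethylsilyl ether of 25 (1R,4R) | O=C1C[C@](C(C)=C)(C(C)(C)CCOC(C)=O)CC[C@@]1(O[Si](CC)(CC)CC)COCc1ccc(OC)cc1
F6 | step 18 | (3S,6R,9R,10R)-10-bromo-3-(chloromethyl)-3,9-dihydroxy-11,11-dimethyl-7-methylidenespiro[5.5]undecan-2-one | C=C1C[C@@H](O)[C@H](Br)C(C)(C)[C@@]12CC[C@@](O)(CCl)C(=O)C2
F7 | step 18 | (3S,6R,10R)-10-bromo-3-(chloromethyl)-3-hydroxy-11,11-dimethyl-7-methylidenespiro[5.5]undecane-2,9-dione | C=C1CC(=O)[C@H](Br)C(C)(C)[C@@]12CC[C@@](O)(CCl)C(=O)C2
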